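**Plan**
- The target is a 2-arylbenzofuran with a pentasubstituted aryl ring: C1′ benzofuran-2-yl, C2′ prenyl, C3′ OH, C5′ OMe, C6′ prenyl. It has no stereocentre and no E/Z alkene, so no stereocontrol is needed.
- Enabling feature: C1′ and C6′ are neighbours, and C6′ sits beside the C5′ methoxy oxygen. This is the pattern left when a nucleophile and then an electrophile add across a 3-methoxybenzyne.
- Retrosynthesis: two O-protecting groups are removed, then the C2–C1′ biaryl bond and the C6′–CH2 bond are cut together. This gives a C1′–C6′ aryne, a 2-magnesiated 6-silyloxybenzofuran and prenyl bromide.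
- The aryne comes from an arene with iodine at C6′ and a 4-chlorobenzenesulfonate at C1′. That arene traces back through two directed ortho-metalations (C6′–I, C2′–prenyl) to the bis-MOM ether of 5-methoxyresorcinol.
- Forward: no ring is built, since the benzene ring and the benzofuran are bought intact. The C2′ prenyl group goes on first, then iodine, then the sulfonates. Both halves and the second prenyl group are joined in one flask, and base frees the two phenols.

Key step: step 7

Remark: primed locants refer to the pentasubstituted benzene ring as defined above, and prenyl means 3-methylbut-2-enyl. The four starting materials are assumed to be catalogue compounds.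

**Step 1**
Reactants: 1 5-methoxyresorcinol
Product: 2 1-methoxy-3,5-bis(methoxymethoxy)benzene
Conditions: NaH, MOMCl, DMF, 0 °C to rt
Reagents that add atoms: chloromethyl methyl ether (MOMCl), COCCl
Why: Williamson-type O-alkylation of the sodium bis-phenoxide with the hard electrophile MOMCl masks both phenols as acetals that survive organolithium reagents and are the strongest directing groups on the ring.

**Step 2**
Reactants: 2 1-methoxy-3,5-bis(methoxymethoxy)benzene; 3 prenyl bromide (1-bromo-3-methylbut-2-ene)
Product: 5 5-methoxy-1,3-bis(methoxymethoxy)-2-(3-methylbut-2-enyl)benzene, via 2-lithio arene 4 (not isolated)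
Conditions: n-BuLi, THF, 0 °C to rt; then 3, −78 °C to rt
Reagents that add atoms: prenyl bromide 3, CC(C)=CCBr
Why: Directed ortho-metalation removes the proton between the two chelating OMOM groups in preference to those beside the weaker methoxy director, and the aryllithium displaces bromide at the primary carbon of prenyl bromide (SN2), which fixes the C2′ prenyl group.

**Step 3**
Reactants: 5 5-methoxy-1,3-bis(methoxymethoxy)-2-(3-methylbut-2-enyl)benzene
Product: 7 2-iodo-1-methoxy-3,5-bis(methoxymethoxy)-4-(3-methylbut-2-enyl)benzene, via ring-lithiated arene 6 (not isolated)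
Conditions: n-BuLi, THF, −20 to 0 °C; then I2, THF, −78 °C to rt; aq. Na2S2O3 work-up
Reagents that add atoms: iodine, [I][I]
Why: A second directed ortho-metalation takes one of the two equivalent remaining ring protons, each held between an OMOM and an OMe group and therefore removed faster than the benzylic-allylic CH2 protons, and iodinolysis of the C–Li bond places iodine at C6′.

**Step 4**
Reactants: 7 2-iodo-1-methoxy-3,5-bis(methoxymethoxy)-4-(3-methylbut-2-enyl)benzene
Product: 8 4-iodo-5-methoxy-2-(3-methylbut-2-enyl)benzene-1,3-diol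
Conditions: conc. aq. HCl (catalytic), MeOH, 35 °C, stopped at full conversion
Reagents that add atoms: none
Why: Acid-catalysed acetal exchange with methanol frees both phenols under the mild conditions customary for MOM ethers of ortho-prenylphenols, kept short and only gently warm so that chroman formation and protodeiodination stay slow.

**Step 5**
Reactants: 8 4-iodo-5-methoxy-2-(3-methylbut-2-enyl)benzene-1,3-diol; 9 4-chlorobenzenesulfonyl chloride
Product: 10 4-iodo-5-methoxy-2-(3-methylbut-2-enyl)-1,3-phenylene bis(4-chlorobenzenesulfonate)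
Conditions: 9 (2.4 equiv), Et3N, DMAP (cat.), CH2Cl2, 0 °C to rt
Reagents that add atoms: 4-chlorobenzenesulfonyl chloride 9, O=S(=O)(Cl)c1ccc(Cl)cc1
Why: DMAP-catalysed O-sulfonylation of both phenols gives in one operation the leaving group at C1′ beside the iodine and a Grignard-tolerant, base-labile protecting group at C3′.

**Step 6**
Reactants: 11 benzofuran-6-ol
Product: 12 6-(triisopropylsilyloxy)benzofuran
Conditions: TIPSCl, imidazole, DMF, rt
Reagents that add atoms: chlorotriisopropylsilane (TIPSCl), CC(C)[Si](Cl)(C(C)C)C(C)C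
Why: Imidazole-promoted silylation gives a bulky aryl silyl ether that withstands n-BuLi and Grignard reagents and is a poor ortho director, so the later metalation goes to the acidic furan C2–H.

**Step 7**
Reactants: 10 4-iodo-5-methoxy-2-(3-methylbut-2-enyl)-1,3-phenylene bis(4-chlorobenzenesulfonate); 12 6-(triisopropylsilyloxy)benzofuran; 3 prenyl bromide
Product: 18 5-methoxy-2,4-bis(3-methylbut-2-enyl)-3-[6-(triisopropylsilyloxy)benzofuran-2-yl]phenyl 4-chlorobenzenesulfonate, via 2-lithiobenzofuran 13 (not isolated), via benzofuran-2-ylmagnesium bromide 14 (not isolated), via arylmagnesium chloride 15 (not isolated), via C1′–C6′ aryne 16 (not isolated), via biaryl Grignard reagent 17 (not isolated)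
Conditions: 12 (2 equiv), n-BuLi, THF, −78 to −20 °C, then MgBr2·OEt2, 0 °C; separately 10, i-PrMgCl·LiCl (1.05 equiv), THF, −78 °C; combine at −78 °C, warm to rt; then CuBr·SMe2 (20 mol %), 3 (excess), −20 °C to rt
Reagents that add atoms: prenyl bromide 3, CC(C)=CCBr
Why: Iodine–magnesium exchange at C6′ of 10 is fast at −78 °C because the flanking methoxy and sulfonyloxy groups stabilise arylmagnesium 15, which on warming expels the C1′ 4-chlorobenzenesulfonate and becomes aryne 16. The slim sp2 Grignard reagent 14, present in excess so that it outruns the hindered 15 as nucleophile, adds across the strained triple bond (carbomagnesiation), and the resulting arylmagnesium 17 is allylated at the primary carbon of prenyl bromide under CuBr·SMe2 catalysis, so that the C2–C1′ and C6′–CH2 bonds form in one flask. The closest known reaction type is the addition of aryl Grignard reagents to arynes with electrophilic capture of the 2-biarylmagnesium halide, as used for m-terphenyls and dialkylbiarylphosphines, joined to the release of arynes from 2-magnesiated aryl sulfonates. No ring is closed and no stereocentre is created. The selectivity needed is attack at C1′ rather than C6′: the σ-withdrawing C5′ oxygen distorts the aryne so that C1′ is the more linear, more electrophilic terminus and the developing carbanion sits at C6′ next to that oxygen, a bias that should outweigh the steric demand of the C2′ CH2 group toward a five-membered heteroaryl nucleophile without ortho substituents. The C3′ sulfonate is para to magnesium and cannot eliminate, and preparing 14 by lithiation and transmetalation rather than with a magnesium amide keeps the flask free of an N–H amine that could protonate 17 or add to 16.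

**Step 8**
Reactants: 18 5-methoxy-2,4-bis(3-methylbut-2-enyl)-3-[6-(triisopropylsilyloxy)benzofuran-2-yl]phenyl 4-chlorobenzenesulfonate
Product: 19 2-[3-hydroxy-5-methoxy-2,6-bis(3-methylbut-2-enyl)phenyl]benzofuran-6-ol (target)
Conditions: KOH (excess), 1,4-dioxane/H2O, 90 °C; then cold 1 M HCl to pH 5
Reagents that add atoms: none
Why: Hydroxide attacks sulfur of the aryl arenesulfonate and silicon of the aryl silyl ether (saponification-type S–O and Si–O cleavage with phenoxide leaving groups), the alcohol-free medium prevents formation of an alkyl sulfonate that could O-alkylate the product, and the prenyl groups, methyl ether and benzofuran are inert to aqueous base.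

**Compound list**
1 | 5-methoxyresorcinol (5-methoxybenzene-1,3-diol) | COc1cc(O)cc(O)c1 | starting material
2 | 1-methoxy-3,5-bis(methoxymethoxy)benzene | COCOc1cc(OC)cc(OCOC)c1 | intermediate
3 | prenyl bromide (1-bromo-3-methylbut-2-ene) | CC(C)=CCBr | starting material
4 | [4-methoxy-2,6-bis(methoxymethoxy)phenyl]lithium | [Li]c1c(OCOC)cc(OC)cc1OCOC | intermediate
5 | 5-methoxy-1,3-bis(methoxymethoxy)-2-(3-methylbut-2-enyl)benzene | COCOc1cc(OC)cc(OCOC)c1CC=C(C)C | intermediate
6 | [6-methoxy-2,4-bis(methoxymethoxy)-3-(3-methylbut-2-enyl)phenyl]lithium | COCOc1cc(OC)c([Li])c(OCOC)c1CC=C(C)C | intermediate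
7 | 2-iodo-1-methoxy-3,5-bis(methoxymethoxy)-4-(3-methylbut-2-enyl)benzene | COCOc1cc(OC)c(I)c(OCOC)c1CC=C(C)C | intermediate
8 | 4-iodo-5-methoxy-2-(3-methylbut-2-enyl)benzene-1,3-diol | COc1cc(O)c(CC=C(C)C)c(O)c1I | intermediate
9 | 4-chlorobenzenesulfonyl chloride | O=S(=O)(Cl)c1ccc(Cl)cc1 | starting material
10 | 4-iodo-5-methoxy-2-(3-methylbut-2-enyl)-1,3-phenylene bis(4-chlorobenzenesulfonate) | COc1cc(OS(=O)(=O)c2ccc(Cl)cc2)c(CC=C(C)C)c(OS(=O)(=O)c2ccc(Cl)cc2)c1I | intermediate
11 | benzofuran-6-ol | Oc1ccc2ccoc2c1 | starting material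
12 | 6-(triisopropylsilyloxy)benzofuran | CC(C)[Si](Oc1ccc2ccoc2c1)(C(C)C)C(C)C | intermediate
13 | [6-(triisopropylsilyloxy)benzofuran-2-yl]lithium | [Li]c1cc2ccc(O[Si](C(C)C)(C(C)C)C(C)C)cc2o1 | intermediate
14 | [6-(triisopropylsilyloxy)benzofuran-2-yl]magnesium bromide | Br[Mg]c1cc2ccc(O[Si](C(C)C)(C(C)C)C(C)C)cc2o1 | intermediate
15 | [2-methoxy-4,6-bis(4-chlorophenylsulfonyloxy)-5-(3-methylbut-2-enyl)phenyl]magnesium chloride | COc1cc(OS(=O)(=O)c2ccc(Cl)cc2)c(CC=C(C)C)c(OS(=O)(=O)c2ccc(Cl)cc2)c1[Mg]Cl | intermediate
16 | 3-methoxy-5-(4-chlorophenylsulfonyloxy)-6-(3-methylbut-2-enyl)-1,2-didehydrobenzene (C1′–C6′ aryne) | COC1=CC(OS(=O)(=O)c2ccc(Cl)cc2)=C(CC=C(C)C)C#C1 | intermediate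
17 | {6-methoxy-4-(4-chlorophenylsulfonyloxy)-3-(3-methylbut-2-enyl)-2-[6-(triisopropylsilyloxy)benzofuran-2-yl]phenyl}magnesium bromide | COc1cc(OS(=O)(=O)c2ccc(Cl)cc2)c(CC=C(C)C)c(-c2cc3ccc(O[Si](C(C)C)(C(C)C)C(C)C)cc3o2)c1[Mg]Br | intermediate
18 | 5-methoxy-2,4-bis(3-methylbut-2-enyl)-3-[6-(triisopropylsilyloxy)benzofuran-2-yl]phenyl 4-chlorobenzenesulfonate | COc1cc(OS(=O)(=O)c2ccc(Cl)cc2)c(CC=C(C)C)c(-c2cc3ccc(O[Si](C(C)C)(C(C)C)C(C)C)cc3o2)c1CC=C(C)C | intermediate
19 | 2-[3-hydroxy-5-methoxy-2,6-bis(3-methylbut-2-enyl)phenyl]benzofuran-6-ol (CNP0324103.0) | COc1cc(O)c(CC=C(C)C)c(-c2cc3ccc(O)cc3o2)c1CC=C(C)C | target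

**Total step count:** 8
**Longest linear sequence:** 7 steps (1, 2, 3, 4, 5, 7, 8)

**Steps most likely to fail**

**Step 7.**
- What may go wrong: the aryne may be intercepted by its own precursor 15 or by a prenyl double bond before 14 adds. Part of the addition may take place at C6′. The doubly flanked arylmagnesium 17 may pick up a proton faster than it is allylated.
- Fallback: no aryne, with the two bonds made by separate palladium-catalysed cross-couplings. It sets out from 8 and comes back to the route at 19.
- The less hindered C3′ hydroxyl of 8 is silylated (TIPSCl, imidazole, DMF) to the mono-TIPS iodophenol F1. The remaining C1′ hydroxyl is converted (Tf2O, pyridine, CH2Cl2, 0 °C) into the iodo triflate F2.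
- A Stille coupling with tributyl(3-methylbut-2-enyl)stannane (Pd2(dba)3, AsPh3, DMF, 60 °C, no chloride additive) should engage only the C6′ iodide and give the diprenyl triflate F3.
- Organolithium 13, made from 12 as in step 7, is transmetalated with ZnCl2 to benzofuran-2-ylzinc chloride F4. This is joined to F3 in a Negishi coupling (Pd(OAc)2, SPhos, THF, 65 °C) to give the bis-TIPS ether of the target F5. Bu4NF in THF then gives 19.

**Step 4.**
- What may go wrong: a liberated phenol may cyclise under acid onto the neighbouring prenyl double bond. The very electron-rich ring may also lose iodine by protonation.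
- Fallback: fluoride-labile acetals, so that no acid is used. It sets out from 1 and comes back at 8.
- Compound 1 is alkylated with SEMCl (NaH, DMF) to the bis-SEM ether F6.
- n-BuLi gives the C2-lithiated bis-SEM ether F7, which with 3 gives the prenylated bis-SEM ether F8.
- A second metalation gives the ring-lithiated prenyl arene F9, and iodine then gives the iodinated bis-SEM ether F10.
- Bu4NF (THF/DMPU, 60 °C) attacks silicon and fragments both acetals under basic conditions, which gives 8.

**Step 3.**
- What may go wrong: deprotonation may occur at the doubly activated benzylic-allylic CH2, followed by double-bond migration or side-chain iodination. Ring metalation may also be incomplete.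
- Fallback: electrophilic aromatic substitution in place of deprotonation. It sets out from 5 and comes back at 7.
- N-iodosuccinimide in MeCN at 0 °C in the dark should iodinate one of the two equivalent free ring positions. The trialkoxy-substituted ring is a much better nucleophile than the trisubstituted alkene, and iodonium formation at the alkene is reversible while both phenols stay masked.
- No compound outside the list is made (entry F0).

**Further compounds**
F1 | step 7 | 2-iodo-3-methoxy-6-(3-methylbut-2-enyl)-5-(triisopropylsilyloxy)phenol | COc1cc(O[Si](C(C)C)(C(C)C)C(C)C)c(CC=C(C)C)c(O)c1I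
F2 | step 7 | 2-iodo-3-methoxy-6-(3-methylbut-2-enyl)-5-(triisopropylsilyloxy)phenyl trifluoromethanesulfonate | COc1cc(O[Si](C(C)C)(C(C)C)C(C)C)c(CC=C(C)C)c(OS(=O)(=O)C(F)(F)F)c1I
F3 | step 7 | 3-methoxy-2,6-bis(3-methylbut-2-enyl)-5-(triisopropylsilyloxy)phenyl trifluoromethanesulfonate | COc1cc(O[Si](C(C)C)(C(C)C)C(C)C)c(CC=C(C)C)c(OS(=O)(=O)C(F)(F)F)c1CC=C(C)C
F4 | step 7 | [6-(triisopropylsilyloxy)benzofuran-2-yl]zinc chloride | Cl[Zn]c1cc2ccc(O[Si](C(C)C)(C(C)C)C(C)C)cc2o1
F5 | step 7 | 2-[3-methoxy-2,6-bis(3-methylbut-2-enyl)-5-(triisopropylsilyloxy)phenyl]-6-(triisopropylsilyloxy)benzofuran | COc1cc(O[Si](C(C)C)(C(C)C)C(C)C)c(CC=C(C)C)c(-c2cc3ccc(O[Si](C(C)C)(C(C)C)C(C)C)cc3o2)c1CC=C(C)C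
F6 | step 4 | 1-methoxy-3,5-bis{[2-(trimethylsilyl)ethoxy]methoxy}benzene | COc1cc(OCOCC[Si](C)(C)C)cc(OCOCC[Si](C)(C)C)c1
F7 | step 4 | (4-methoxy-2,6-bis{[2-(trimethylsilyl)ethoxy]methoxy}phenyl)lithium | [Li]c1c(OCOCC[Si](C)(C)C)cc(OC)cc1OCOCC[Si](C)(C)C
F8 | step 4 | 5-methoxy-2-(3-methylbut-2-enyl)-1,3-bis{[2-(trimethylsilyl)ethoxy]methoxy}benzene | COc1cc(OCOCC[Si](C)(C)C)c(CC=C(C)C)c(OCOCC[Si](C)(C)C)c1
F9 | step 4 | (6-methoxy-3-(3-methylbut-2-enyl)-2,4-bis{[2-(trimethylsilyl)ethoxy]methoxy}phenyl)lithium | COc1cc(OCOCC[Si](C)(C)C)c(CC=C(C)C)c(OCOCC[Si](C)(C)C)c1[Li]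
F10 | step 4 | 2-iodo-1-methoxy-4-(3-methylbut-2-enyl)-3,5-bis{[2-(trimethylsilyl)ethoxy]methoxy}benzene | COc1cc(OCOCC[Si](C)(C)C)c(CC=C(C)C)c(OCOCC[Si](C)(C)C)c1I
F0 | step 3 | none | none
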